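**Retrosynthetic overview**

1. Rings A–F run from the 2,4,6-trihydroxyphenoxy end to the 3,4,5-trihydroxyphenyl end, with ethers A1–O–B1, B6–O–C1, C4–O–D1, D6–O–E1 and E4–O–F1. The plan rests on ring D, which has five adjacent oxygenated carbons (D1, D6, D5, D4, D3) and a single CH (D2). A squarate supplies D1, D6, D5 and D4 with their oxygens, and a 1-ethoxyvinyl group supplies D3 (with its oxygen) and D2.
2. Last steps: cleavage of thirteen methyl ethers and one ethyl ether; before that, the C3 and C5 hydroxyls come from a double Baeyer–Villiger oxidation of a ring C dialdehyde; before that, C4–O–D1 is made by SNAr of the free D1 phenol on an ABC fragment whose C4–F lies between two formyl groups.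
3. DEF trimer: ring D is closed by thermal ring expansion of a 2-aryloxy-4-(1-ethoxyvinyl)-3,4-dimethoxycyclobutenone. This comes from a mixed aryl methyl squarate (EF phenol, squaric dichloride, methanol), 1-ethoxyvinyllithium and methyl triflate. The EF phenol comes from syringaldehyde and 5-bromo-1,2,3-trimethoxybenzene by copper ether coupling and Baeyer–Villiger oxidation.
4. ABC fragment: A1–O–B1 by copper coupling of 2,4,6-trimethoxyphenol with 2-bromo-4,5,6-trimethoxybenzaldehyde, Baeyer–Villiger oxidation to the B6 phenol, then copper coupling (B6–O–C1) with acetal-masked 5-bromo-2-fluoroisophthalaldehyde and unmasking.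
5. Ring order: rings A, B, C, E and F are bought as benzene rings; ring D is the only ring formed, in step 6.

Key step: step 6

Remark on the chemistry: the target has no stereocentre; the cyclobutenone precursor of the key step is made as the racemate because its one stereocentre is lost in the ring expansion.

**Route**

Step 1
Reactants: 1 syringaldehyde (4-hydroxy-3,5-dimethoxybenzaldehyde); 2 5-bromo-1,2,3-trimethoxybenzene
Product: 3 3,5-dimethoxy-4-(3,4,5-trimethoxyphenoxy)benzaldehyde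
Conditions: CuI (10 mol%), picolinic acid (20 mol%), K3PO4, DMSO, 100 °C, Ar
Reagents that add atoms: none
Why: Ullmann-type copper-catalysed diaryl ether synthesis, in which the picolinic acid system should tolerate the di-ortho-substituted phenoxide and the bromide is unhindered at the reacting carbon.

Step 2
Reactants: 3 3,5-dimethoxy-4-(3,4,5-trimethoxyphenoxy)benzaldehyde
Product: 5 3,5-dimethoxy-4-(3,4,5-trimethoxyphenoxy)phenol (EF phenol), via aryl formate 4 (not isolated)
Conditions: mCPBA, CH2Cl2, 0 °C → rt; then K2CO3 (cat.), MeOH, rt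
Reagents that add atoms: 3-chloroperoxybenzoic acid (mCPBA), O=C(OO)c1cccc(Cl)c1
Why: Baeyer–Villiger oxidation of an electron-rich benzaldehyde (para-aryloxy, as in the conversion of 3,4,5-trimethoxybenzaldehyde to its phenol) should proceed by aryl migration to the formate, which is removed by methanolysis.

Step 3
Reactants: 6 squaric acid
Product: 7 3,4-dichlorocyclobut-3-ene-1,2-dione (squaric dichloride)
Conditions: (COCl)2 (2.2 equiv), DMF (cat.), CH2Cl2, 40 °C
Reagents that add atoms: oxalyl chloride, ClC(=O)C(=O)Cl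
Why: Vilsmeier-type conversion of the two vinylogous carboxylic acid hydroxyls into chlorides, the standard preparation of this dichloride.

Step 4
Reactants: 7 squaric dichloride; 5 EF phenol
Product: 9 3-[3,5-dimethoxy-4-(3,4,5-trimethoxyphenoxy)phenoxy]-4-methoxycyclobut-3-ene-1,2-dione, via 3-chloro-4-methoxycyclobutenedione 8 (not isolated)
Conditions: MeOH (1.0 equiv), CH2Cl2, –20 → 0 °C; then 5, iPr2NEt (1.2 equiv), –40 °C → rt
Reagents that add atoms: methanol, CO
Why: Two successive addition–elimination reactions at the vinylogous acid chloride carbons (squarate esterification); methanol is introduced first so that the phenoxide is the only nucleophile present once the labile aryl ester exists, and chloride is the leaving group each time.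

Step 5
Reactants: 9 mixed aryl methyl squarate; 10 ethyl vinyl ether
Product: 13 2-[3,5-dimethoxy-4-(3,4,5-trimethoxyphenoxy)phenoxy]-4-(1-ethoxyvinyl)-3,4-dimethoxycyclobut-2-en-1-one (racemic), via 1-ethoxyvinyllithium 11 (not isolated), via lithium cyclobutenolate 12 (not isolated)
Conditions: 10, t-BuLi, THF, –78 → 0 °C; then 9, THF, –78 °C; then MeOTf, –78 → 0 °C; NaHCO3 work-up, Et3N-deactivated silica
Reagents that add atoms: methyl trifluoromethanesulfonate, COS(=O)(=O)C(F)(F)F
Why: 1,2-addition of an α-alkoxyvinyllithium to a squarate followed by O-methylation of the lithium alkoxide is the standard entry to 4-alkenyl-4-alkoxycyclobutenones; the carbonyl next to the methoxy-bearing carbon should react because it is the vinylogous ester of the weaker aryloxy donor and is further from the bulky aryloxy group, so the new stereocentre (racemic, no control needed) sits beside C–OMe and the retained carbonyl beside C–OAr.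

Step 6
Reactants: 13 cyclobutenone precursor
Product: 16 2-[3,5-dimethoxy-4-(3,4,5-trimethoxyphenoxy)phenoxy]-5-ethoxy-3,4-dimethoxyphenol (DEF phenol), via dienylketene 14 (not isolated), via cyclohexadienone 15 (not isolated)
Conditions: toluene (0.01 M, degassed, base-washed glassware), 110 °C, Ar
Reagents that add atoms: none
Why: Heating should open the C1–C4 bond of 13 in a conrotatory four-electron electrocyclic reaction to the (Z)-dienylketene 14, whose ketene carbon and terminal vinyl CH2 then join in a six-electron electrocyclization that forms the D1–D2 bond and closes ring D as cyclohexadienone 15, and enolization gives phenol 16. The closest known reaction is the thermal ring expansion of squarate-derived 4-alkenyl-4-alkoxycyclobutenones to oxygenated phenols and hydroquinones (Moore rearrangement), which includes α-alkoxyvinyl cases. Ring D, the only ring formed, is closed by a disrotatory 6π electrocyclization of the ketene-terminated triene. No stereocentre is created and the single stereocentre of 13 is destroyed. The step needs torquoselectivity: the methoxy donor on C4 should rotate outward, which turns the ethoxyvinyl group inward and places it cis to the ketene. The oxygen pattern is fixed by step 5: the ketene carbon becomes D1 and carries the only free hydroxyl, the aryloxy carbon becomes D6, the two methoxy carbons become D5 and D4, and the ethoxyvinyl carbons become D3 and D2.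

Step 7
Reactants: 2 5-bromo-1,2,3-trimethoxybenzene
Product: 17 2-bromo-4,5,6-trimethoxybenzaldehyde
Conditions: Cl2CHOMe, TiCl4, CH2Cl2, –10 → 0 °C; then H2O
Reagents that add atoms: dichloromethyl methyl ether, COC(Cl)Cl; water, O
Why: Rieche formylation, for which the only free ring positions are the two equivalent ones ortho to bromine and ortho/para to methoxy groups, so a single aldehyde should form.

Step 8
Reactants: 17 2-bromo-4,5,6-trimethoxybenzaldehyde; 18 2,4,6-trimethoxyphenol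
Product: 19 2,3,4-trimethoxy-6-(2,4,6-trimethoxyphenoxy)benzaldehyde
Conditions: CuI (10 mol%), picolinic acid (20 mol%), K3PO4, DMSO, 90 °C, Ar
Reagents that add atoms: none
Why: Ullmann-type diaryl ether synthesis in which the bromide is activated by the ortho formyl group and has one free ortho position, which offsets the hindrance of the 2,6-dimethoxyphenoxide.

Step 9
Reactants: 19 AB aldehyde
Product: 21 2,3,4-trimethoxy-6-(2,4,6-trimethoxyphenoxy)phenol (AB phenol), via aryl formate 20 (not isolated)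
Conditions: mCPBA, CH2Cl2, 0 °C → rt; then K2CO3 (cat.), MeOH, rt
Reagents that add atoms: 3-chloroperoxybenzoic acid (mCPBA), O=C(OO)c1cccc(Cl)c1
Why: Baeyer–Villiger oxidation of a benzaldehyde with ortho and para oxygen donors should give the formate by aryl migration, and methanolysis frees the B6 hydroxyl.

Step 10
Reactants: 22 5-bromo-2-fluoro-1,3-dimethylbenzene
Product: 23 5-bromo-1,3-bis(dibromomethyl)-2-fluorobenzene
Conditions: NBS (4.4 equiv), AIBN (cat.), PhCF3, 100 °C, hν
Reagents that add atoms: N-bromosuccinimide, O=C1CCC(=O)N1Br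
Why: Wohl–Ziegler radical bromination, which should take each benzylic methyl to the dibromomethyl stage on this electron-poor ring without nuclear bromination.

Step 11
Reactants: 23 tetrabromide
Product: 24 5-bromo-2-fluorobenzene-1,3-dicarbaldehyde
Conditions: AgNO3, EtOH/H2O, 80 °C
Reagents that add atoms: water, O
Why: Silver-assisted hydrolysis of benzylic gem-dibromides to aldehydes under non-basic conditions, which leaves the activated C–F bond untouched.

Step 12
Reactants: 24 fluoro-dialdehyde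
Product: 25 5-bromo-1,3-bis(dimethoxymethyl)-2-fluorobenzene
Conditions: HC(OMe)3, TsOH·H2O (cat.), MeOH, 50 °C
Reagents that add atoms: trimethyl orthoformate, COC(OC)OC; methanol, CO
Why: Acid-catalysed acetal formation, which removes the activation of the fluoride so that the next coupling can occur only at bromine.

Step 13
Reactants: 21 AB phenol; 25 bis-acetal bromide
Product: 26 1,3-bis(dimethoxymethyl)-2-fluoro-5-[2,3,4-trimethoxy-6-(2,4,6-trimethoxyphenoxy)phenoxy]benzene
Conditions: CuI (20 mol%), picolinic acid (40 mol%), K3PO4, DMSO, 100 °C, Ar (25 in excess)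
Reagents that add atoms: none
Why: Ullmann-type diaryl ether synthesis between a di-ortho-substituted phenoxide and a small bromide with two free ortho positions, with the unactivated C–F bond and the acetals inert to base.

Step 14
Reactants: 26 ABC bis-acetal
Product: 27 2-fluoro-5-[2,3,4-trimethoxy-6-(2,4,6-trimethoxyphenoxy)phenoxy]benzene-1,3-dicarbaldehyde
Conditions: HCl (1 M aq.), THF, rt
Reagents that add atoms: water, O
Why: Acid hydrolysis of dimethyl acetals, to which aryl methyl ethers and diaryl ethers are stable.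

Step 15
Reactants: 16 DEF phenol; 27 ABC fluoro-dialdehyde
Product: 28 2-{2-[3,5-dimethoxy-4-(3,4,5-trimethoxyphenoxy)phenoxy]-5-ethoxy-3,4-dimethoxyphenoxy}-5-[2,3,4-trimethoxy-6-(2,4,6-trimethoxyphenoxy)phenoxy]benzene-1,3-dicarbaldehyde
Conditions: Cs2CO3, DMF, 60 °C, Ar
Reagents that add atoms: none
Why: Nucleophilic aromatic substitution of a fluoride flanked by two ortho formyl groups by the only free phenoxide, through a Meisenheimer intermediate stabilized by both aldehydes.

Step 16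
Reactants: 28 hexa-aryl dialdehyde
Product: 30 2-{2-[3,5-dimethoxy-4-(3,4,5-trimethoxyphenoxy)phenoxy]-5-ethoxy-3,4-dimethoxyphenoxy}-5-[2,3,4-trimethoxy-6-(2,4,6-trimethoxyphenoxy)phenoxy]benzene-1,3-diol, via bis-formate 29 (not isolated)
Conditions: mCPBA (3 equiv), CH2Cl2, 0 °C → rt; then K2CO3 (cat.), MeOH, rt, Ar
Reagents that add atoms: 3-chloroperoxybenzoic acid (mCPBA), O=C(OO)c1cccc(Cl)c1
Why: Double Baeyer–Villiger oxidation of ortho-aryloxybenzaldehydes, the usual continuation of the fluorobenzaldehyde route to oxygenated diaryl ethers, followed by methanolysis of the two formates.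

Step 17
Reactants: 30 protected hexamer diol
Product: 31 CNP0218077.0, 2-{2-[3,5-dihydroxy-4-(3,4,5-trihydroxyphenoxy)phenoxy]-3,4,5-trihydroxyphenoxy}-5-[2,3,4-trihydroxy-6-(2,4,6-trihydroxyphenoxy)phenoxy]benzene-1,3-diol
Conditions: BBr3 (excess), CH2Cl2, –78 °C → rt; then H2O, 0 °C, degassed; Sephadex LH-20 under Ar
Reagents that add atoms: none
Why: Lewis acid cleavage of the thirteen aryl methyl ethers and the aryl ethyl ether by BBr3, to which diaryl ether bonds are stable.

**Compound list**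

1 | syringaldehyde (4-hydroxy-3,5-dimethoxybenzaldehyde) | COc1cc(C=O)cc(OC)c1O | starting material
2 | 5-bromo-1,2,3-trimethoxybenzene | COc1cc(Br)cc(OC)c1OC | starting material
3 | 3,5-dimethoxy-4-(3,4,5-trimethoxyphenoxy)benzaldehyde | COc1cc(C=O)cc(OC)c1Oc1cc(OC)c(OC)c(OC)c1 | intermediate
4 | 3,5-dimethoxy-4-(3,4,5-trimethoxyphenoxy)phenyl formate | COc1cc(OC=O)cc(OC)c1Oc1cc(OC)c(OC)c(OC)c1 | intermediate
5 | 3,5-dimethoxy-4-(3,4,5-trimethoxyphenoxy)phenol (EF phenol) | COc1cc(O)cc(OC)c1Oc1cc(OC)c(OC)c(OC)c1 | intermediate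
6 | squaric acid | OC1=C(O)C(=O)C1=O | starting material
7 | 3,4-dichlorocyclobut-3-ene-1,2-dione | ClC1=C(Cl)C(=O)C1=O | intermediate
8 | 3-chloro-4-methoxycyclobut-3-ene-1,2-dione | COC1=C(Cl)C(=O)C1=O | intermediate
9 | 3-[3,5-dimethoxy-4-(3,4,5-trimethoxyphenoxy)phenoxy]-4-methoxycyclobut-3-ene-1,2-dione | COC1=C(Oc2cc(OC)c(Oc3cc(OC)c(OC)c(OC)c3)c(OC)c2)C(=O)C1=O | intermediate
10 | ethyl vinyl ether | C=COCC | starting material
11 | 1-ethoxyvinyllithium | [Li]C(=C)OCC | intermediate
12 | lithium 3-[3,5-dimethoxy-4-(3,4,5-trimethoxyphenoxy)phenoxy]-1-(1-ethoxyvinyl)-2-methoxy-4-oxocyclobut-2-en-1-olate (racemic) | [Li+].[O-]C1(C(=C)OCC)C(OC)=C(Oc2cc(OC)c(Oc3cc(OC)c(OC)c(OC)c3)c(OC)c2)C1=O | intermediate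
13 | 2-[3,5-dimethoxy-4-(3,4,5-trimethoxyphenoxy)phenoxy]-4-(1-ethoxyvinyl)-3,4-dimethoxycyclobut-2-en-1-one (racemic) | CCOC(=C)C1(OC)C(OC)=C(Oc2cc(OC)c(Oc3cc(OC)c(OC)c(OC)c3)c(OC)c2)C1=O | intermediate
14 | (3Z)-2-[3,5-dimethoxy-4-(3,4,5-trimethoxyphenoxy)phenoxy]-5-ethoxy-3,4-dimethoxyhexa-1,3,5-trien-1-one | O=C=C(Oc1cc(OC)c(Oc2cc(OC)c(OC)c(OC)c2)c(OC)c1)/C(OC)=C(OC)\C(=C)OCC | intermediate
15 | 2-[3,5-dimethoxy-4-(3,4,5-trimethoxyphenoxy)phenoxy]-5-ethoxy-3,4-dimethoxycyclohexa-2,4-dien-1-one | CCOC1=C(OC)C(OC)=C(Oc2cc(OC)c(Oc3cc(OC)c(OC)c(OC)c3)c(OC)c2)C(=O)C1 | intermediate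
16 | 2-[3,5-dimethoxy-4-(3,4,5-trimethoxyphenoxy)phenoxy]-5-ethoxy-3,4-dimethoxyphenol (DEF phenol) | CCOc1cc(O)c(Oc2cc(OC)c(Oc3cc(OC)c(OC)c(OC)c3)c(OC)c2)c(OC)c1OC | intermediate
17 | 2-bromo-4,5,6-trimethoxybenzaldehyde | COc1cc(Br)c(C=O)c(OC)c1OC | intermediate
18 | 2,4,6-trimethoxyphenol | COc1cc(OC)c(O)c(OC)c1 | starting material
19 | 2,3,4-trimethoxy-6-(2,4,6-trimethoxyphenoxy)benzaldehyde | COc1cc(OC)c(Oc2cc(OC)c(OC)c(OC)c2C=O)c(OC)c1 | intermediate
20 | 2,3,4-trimethoxy-6-(2,4,6-trimethoxyphenoxy)phenyl formate | COc1cc(OC)c(Oc2cc(OC)c(OC)c(OC)c2OC=O)c(OC)c1 | intermediate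
21 | 2,3,4-trimethoxy-6-(2,4,6-trimethoxyphenoxy)phenol (AB phenol) | COc1cc(OC)c(Oc2cc(OC)c(OC)c(OC)c2O)c(OC)c1 | intermediate
22 | 5-bromo-2-fluoro-1,3-dimethylbenzene | Cc1cc(Br)cc(C)c1F | starting material
23 | 5-bromo-1,3-bis(dibromomethyl)-2-fluorobenzene | Fc1c(C(Br)Br)cc(Br)cc1C(Br)Br | intermediate
24 | 5-bromo-2-fluorobenzene-1,3-dicarbaldehyde | O=Cc1cc(Br)cc(C=O)c1F | intermediate
25 | 5-bromo-1,3-bis(dimethoxymethyl)-2-fluorobenzene | COC(OC)c1cc(Br)cc(C(OC)OC)c1F | intermediate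
26 | 1,3-bis(dimethoxymethyl)-2-fluoro-5-[2,3,4-trimethoxy-6-(2,4,6-trimethoxyphenoxy)phenoxy]benzene | COc1cc(OC)c(Oc2cc(OC)c(OC)c(OC)c2Oc2cc(C(OC)OC)c(F)c(C(OC)OC)c2)c(OC)c1 | intermediate
27 | 2-fluoro-5-[2,3,4-trimethoxy-6-(2,4,6-trimethoxyphenoxy)phenoxy]benzene-1,3-dicarbaldehyde | COc1cc(OC)c(Oc2cc(OC)c(OC)c(OC)c2Oc2cc(C=O)c(F)c(C=O)c2)c(OC)c1 | intermediate
28 | 2-{2-[3,5-dimethoxy-4-(3,4,5-trimethoxyphenoxy)phenoxy]-5-ethoxy-3,4-dimethoxyphenoxy}-5-[2,3,4-trimethoxy-6-(2,4,6-trimethoxyphenoxy)phenoxy]benzene-1,3-dicarbaldehyde | COc1cc(OC)c(Oc2cc(OC)c(OC)c(OC)c2Oc2cc(C=O)c(Oc3cc(OCC)c(OC)c(OC)c3Oc3cc(OC)c(Oc4cc(OC)c(OC)c(OC)c4)c(OC)c3)c(C=O)c2)c(OC)c1 | intermediate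
29 | 2-{2-[3,5-dimethoxy-4-(3,4,5-trimethoxyphenoxy)phenoxy]-5-ethoxy-3,4-dimethoxyphenoxy}-5-[2,3,4-trimethoxy-6-(2,4,6-trimethoxyphenoxy)phenoxy]benzene-1,3-diyl diformate | COc1cc(OC)c(Oc2cc(OC)c(OC)c(OC)c2Oc2cc(OC=O)c(Oc3cc(OCC)c(OC)c(OC)c3Oc3cc(OC)c(Oc4cc(OC)c(OC)c(OC)c4)c(OC)c3)c(OC=O)c2)c(OC)c1 | intermediate
30 | 2-{2-[3,5-dimethoxy-4-(3,4,5-trimethoxyphenoxy)phenoxy]-5-ethoxy-3,4-dimethoxyphenoxy}-5-[2,3,4-trimethoxy-6-(2,4,6-trimethoxyphenoxy)phenoxy]benzene-1,3-diol | COc1cc(OC)c(Oc2cc(OC)c(OC)c(OC)c2Oc2cc(O)c(Oc3cc(OCC)c(OC)c(OC)c3Oc3cc(OC)c(Oc4cc(OC)c(OC)c(OC)c4)c(OC)c3)c(O)c2)c(OC)c1 | intermediate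
31 | CNP0218077.0, 2-{2-[3,5-dihydroxy-4-(3,4,5-trihydroxyphenoxy)phenoxy]-3,4,5-trihydroxyphenoxy}-5-[2,3,4-trihydroxy-6-(2,4,6-trihydroxyphenoxy)phenoxy]benzene-1,3-diol | Oc1cc(O)c(Oc2cc(O)c(O)c(O)c2Oc2cc(O)c(Oc3cc(O)c(O)c(O)c3Oc3cc(O)c(Oc4cc(O)c(O)c(O)c4)c(O)c3)c(O)c2)c(O)c1 | target

**Step count and risks**

Total step count: 17. Longest linear sequence: 8 steps (for example steps 1, 2, 4, 5, 6, 15, 16, 17).

Steps most likely to fail:

1. Step 5. The vinyllithium may add to the other squarate carbonyl or displace the aryloxide by conjugate addition–elimination, and methylation of the hindered lithium alkoxide may be incomplete. The fallback sets out from 7 and 5 and comes back at 13. Squaric dichloride 7 would be treated with two equivalents of EF phenol 5 and iPr2NEt to give the symmetric 3,4-bis[3,5-dimethoxy-4-(3,4,5-trimethoxyphenoxy)phenoxy]cyclobut-3-ene-1,2-dione F1. Its two carbonyl groups are equivalent, so addition of 11 and trapping with MeOTf can give only 2,3-bis[3,5-dimethoxy-4-(3,4,5-trimethoxyphenoxy)phenoxy]-4-(1-ethoxyvinyl)-4-methoxycyclobut-2-en-1-one F2. One equivalent of NaOMe in THF/MeOH at –40 °C should then exchange the aryloxy group on C3, the vinylogous ester carbon, by addition–elimination, releasing 5 and giving 13 with the regiochemistry set by symmetry and not by carbonyl discrimination.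

2. Step 6. The ring opening may be diverted by hydrolysis of the enol ether by traces of acid, by capture of the ketene by adventitious nucleophiles before electrocyclization, or by air oxidation of the electron-rich phenol during heating. The fallback sets out from 5 and comes back at 31, and builds ring D from a bought benzene ring. Copper-catalysed coupling (CuI, picolinic acid, K3PO4, DMSO) of 5 with commercial 2-bromo-3,4,5-trimethoxybenzaldehyde would give 2-[3,5-dimethoxy-4-(3,4,5-trimethoxyphenoxy)phenoxy]-3,4,5-trimethoxybenzaldehyde F3. Baeyer–Villiger oxidation with mCPBA would give 2-[3,5-dimethoxy-4-(3,4,5-trimethoxyphenoxy)phenoxy]-3,4,5-trimethoxyphenyl formate F4, and methanolysis would give 2-[3,5-dimethoxy-4-(3,4,5-trimethoxyphenoxy)phenoxy]-3,4,5-trimethoxyphenol F5, which differs from 16 only in a methoxy group at D3. F5 would take the place of 16 in the chemistry of steps 15 and 16: SNAr on 27 to 2-{2-[3,5-dimethoxy-4-(3,4,5-trimethoxyphenoxy)phenoxy]-3,4,5-trimethoxyphenoxy}-5-[2,3,4-trimethoxy-6-(2,4,6-trimethoxyphenoxy)phenoxy]benzene-1,3-dicarbaldehyde F6, oxidation to the corresponding benzene-1,3-diyl diformate F7, and methanolysis to the corresponding benzene-1,3-diol F8. BBr3 cleavage of the fourteen methyl ethers of F8 would then give 31.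

3. Step 13. Carbon–oxygen bond formation with the di-ortho-substituted, electron-rich phenoxide may be slower than reduction of the bromide or oxidative degradation of the phenol at 100 °C. The fallback sets out from 25 and 21 and comes back at 26. Bromine–lithium exchange of 25 (n-BuLi, THF, –78 °C), trapping with B(OiPr)3 and work-up with aqueous NH4Cl would give [4-fluoro-3,5-bis(dimethoxymethyl)phenyl]boronic acid F9. A Chan–Lam oxidative coupling of F9 with 21 (Cu(OAc)2, pyridine, 4 Å molecular sieves, CH2Cl2, air, rt) should then give 26 at room temperature by a pathway known to accept 2,6-disubstituted phenols.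

**Further compounds**

F1 | step 5 | 3,4-bis[3,5-dimethoxy-4-(3,4,5-trimethoxyphenoxy)phenoxy]cyclobut-3-ene-1,2-dione | O=C1C(=O)C(Oc2cc(OC)c(Oc3cc(OC)c(OC)c(OC)c3)c(OC)c2)=C1Oc1cc(OC)c(Oc2cc(OC)c(OC)c(OC)c2)c(OC)c1
F2 | step 5 | 2,3-bis[3,5-dimethoxy-4-(3,4,5-trimethoxyphenoxy)phenoxy]-4-(1-ethoxyvinyl)-4-methoxycyclobut-2-en-1-one (racemic) | CCOC(=C)C1(OC)C(Oc2cc(OC)c(Oc3cc(OC)c(OC)c(OC)c3)c(OC)c2)=C(Oc2cc(OC)c(Oc3cc(OC)c(OC)c(OC)c3)c(OC)c2)C1=O
F3 | step 6 | 2-[3,5-dimethoxy-4-(3,4,5-trimethoxyphenoxy)phenoxy]-3,4,5-trimethoxybenzaldehyde | COc1cc(C=O)c(Oc2cc(OC)c(Oc3cc(OC)c(OC)c(OC)c3)c(OC)c2)c(OC)c1OC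
F4 | step 6 | 2-[3,5-dimethoxy-4-(3,4,5-trimethoxyphenoxy)phenoxy]-3,4,5-trimethoxyphenyl formate | COc1cc(OC=O)c(Oc2cc(OC)c(Oc3cc(OC)c(OC)c(OC)c3)c(OC)c2)c(OC)c1OC
F5 | step 6 | 2-[3,5-dimethoxy-4-(3,4,5-trimethoxyphenoxy)phenoxy]-3,4,5-trimethoxyphenol | COc1cc(O)c(Oc2cc(OC)c(Oc3cc(OC)c(OC)c(OC)c3)c(OC)c2)c(OC)c1OC
F6 | step 6 | 2-{2-[3,5-dimethoxy-4-(3,4,5-trimethoxyphenoxy)phenoxy]-3,4,5-trimethoxyphenoxy}-5-[2,3,4-trimethoxy-6-(2,4,6-trimethoxyphenoxy)phenoxy]benzene-1,3-dicarbaldehyde | COc1cc(OC)c(Oc2cc(OC)c(OC)c(OC)c2Oc2cc(C=O)c(Oc3cc(OC)c(OC)c(OC)c3Oc3cc(OC)c(Oc4cc(OC)c(OC)c(OC)c4)c(OC)c3)c(C=O)c2)c(OC)c1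
F7 | step 6 | 2-{2-[3,5-dimethoxy-4-(3,4,5-trimethoxyphenoxy)phenoxy]-3,4,5-trimethoxyphenoxy}-5-[2,3,4-trimethoxy-6-(2,4,6-trimethoxyphenoxy)phenoxy]benzene-1,3-diyl diformate | COc1cc(OC)c(Oc2cc(OC)c(OC)c(OC)c2Oc2cc(OC=O)c(Oc3cc(OC)c(OC)c(OC)c3Oc3cc(OC)c(Oc4cc(OC)c(OC)c(OC)c4)c(OC)c3)c(OC=O)c2)c(OC)c1
F8 | step 6 | 2-{2-[3,5-dimethoxy-4-(3,4,5-trimethoxyphenoxy)phenoxy]-3,4,5-trimethoxyphenoxy}-5-[2,3,4-trimethoxy-6-(2,4,6-trimethoxyphenoxy)phenoxy]benzene-1,3-diol | COc1cc(OC)c(Oc2cc(OC)c(OC)c(OC)c2Oc2cc(O)c(Oc3cc(OC)c(OC)c(OC)c3Oc3cc(OC)c(Oc4cc(OC)c(OC)c(OC)c4)c(OC)c3)c(O)c2)c(OC)c1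
F9 | step 13 | [4-fluoro-3,5-bis(dimethoxymethyl)phenyl]boronic acid | OB(O)c1cc(C(OC)OC)c(F)c(C(OC)OC)c1
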